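A direct plan would build the oxolane–lactone core first and attach the furyl chain last. Alkenylcyclopropanol A1 would be ring-expanded and etherified in one step by a chiral ArI(OAc)2 reagent (trivalent iodine), then oxidised (Baeyer–Villiger) to the lactone. The derived aldehyde A2 would be joined to the allylbarium reagent from chloride A3, and carbinol A4 would be oxidised to the ketone. Its weakest steps would be:
(a) the iodane-triggered ring expansion/etherification of A1, which would be without precedent, would have to set two stereocentres by reagent control, and would compete with plain iodoetherification and oxidative opening of the cyclopropanol;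
(b) the EtMgBr/Ti(OiPr)4 cyclopropanation that would make A1, where an α-substituted enoate with two free hydroxyls would divert the titanium reagent;
(c) the allylbarium addition to A2 and re-oxidation of A4, which would need activated barium, α-attack and discrimination against the lactone, and would spend three redox operations on one ketone.

The route rests on the bond between the quaternary oxolane carbon and the methylene that links it to the ketone. Because the ketone is β to the oxolane oxygen through that carbon, O–C(CH3)–CH2–C(=O) is the retron of a ketal substitution. The lactone ring is closed first from an epoxy acid and the oxolane second as a cyclic methyl ketal; its 2-methyloxolan-2-ylium ion is then captured by the enol ether of the complete furyl side chain. This one operation joins the two halves at the ketone oxidation state and sets the quaternary stereocentre anti to the lactone, so no iodane cascade, cyclopropanol or aldehyde–allylmetal redox detour is needed.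

Key step: step 9

Assumption: bromo ketal 1 and 3-(chloromethyl)furan 12 are taken as purchased; 12 is otherwise one operation from furan-3-ylmethanol (SOCl2, pyridine).

**Step 1**
Reactants: 1 2-(2-bromoethyl)-2-methyl-1,3-dioxolane; 2 methacrolein (2-methylprop-2-enal)
Product: 4 2-methyl-5-(2-methyl-1,3-dioxolan-2-yl)pent-1-en-3-ol (racemic), via Grignard reagent 3 (not isolated)
Conditions: Mg, THF, 25–30 °C; then 2, −78 to 0 °C; aq NH4Cl
Reagents that add atoms: none
Why: Grignard 1,2-addition to the enal; the dioxolane masks the ketone, and the racemic carbinol centre is destroyed in step 2.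

**Step 2**
Reactants: 4 2-methyl-5-(2-methyl-1,3-dioxolan-2-yl)pent-1-en-3-ol; 5 triethyl orthoacetate
Product: 7 ethyl (4E)-4-methyl-7-(2-methyl-1,3-dioxolan-2-yl)hept-4-enoate, via ketene acetal 6 (not isolated)
Conditions: 5 (5 equiv), EtCO2H (5 mol%), 140 °C, EtOH distilled off
Reagents that add atoms: none
Why: Johnson–Claisen rearrangement through a chair transition state with the ketal-bearing chain equatorial should give the E trisubstituted olefin and add the two-carbon ester arm.

**Step 3**
Reactants: 7 ethyl (4E)-4-methyl-7-(2-methyl-1,3-dioxolan-2-yl)hept-4-enoate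
Product: 8 ethyl 3-[(2R,3R)-2-methyl-3-[2-(2-methyl-1,3-dioxolan-2-yl)ethyl]oxiran-2-yl]propanoate
Conditions: 1,2:4,5-di-O-isopropylidene-β-D-erythro-hexo-2,3-diulo-2,6-pyranose (D-fructose-derived Shi ketone, 30 mol%), Oxone (2KHSO5·KHSO4·K2SO4), K2CO3, Bu4NHSO4, MeCN/CH2(OMe)2/aq Na2B4O7 buffer (pH 10.5), 0 °C
Reagents that add atoms: potassium peroxymonosulfate [K+].[O-]S(=O)(=O)OO
Why: Shi asymmetric epoxidation (chiral dioxirane, spiro transition state) should deliver oxygen to one face of the E trisubstituted olefin and give the (R,R)-epoxide, which fixes both future C–O stereocentres; ester and ketal are inert at this pH.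

**Step 4**
Reactants: 8 ethyl 3-[(2R,3R)-2-methyl-3-[2-(2-methyl-1,3-dioxolan-2-yl)ethyl]oxiran-2-yl]propanoate
Product: 10 (5S)-5-[(1R)-1-hydroxy-3-(2-methyl-1,3-dioxolan-2-yl)propyl]-5-methyloxolan-2-one, via epoxy acid 9 (not isolated)
Conditions: LiOH·H2O (1.5 equiv), THF/H2O, 0 °C to rt; then 1 M aq HCl (1.5 equiv, pH 3–4), rt
Reagents that add atoms: lithium hydroxide [Li+].[OH-]
Why: Saponification, then acid-promoted epoxy-acid lactonization: the carboxyl opens the epoxide 5-exo at the tertiary carbon with inversion (S) and leaves the secondary carbinol untouched (R), so the lactone ring is closed first.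

**Step 5**
Reactants: 10 (5S)-5-[(1R)-1-hydroxy-3-(2-methyl-1,3-dioxolan-2-yl)propyl]-5-methyloxolan-2-one
Product: 11 (5S)-5-[(2R)-5-methoxy-5-methyloxolan-2-yl]-5-methyloxolan-2-one (both epimers at the ketal carbon)
Conditions: MeOH, pyridinium p-toluenesulfonate (10 mol%), rt; Et3N, evaporation
Reagents that add atoms: methanol CO
Why: Acid-catalysed transketalization exchanges the dioxolane for the five-membered cyclic methyl ketal formed by the secondary hydroxyl, which closes the oxolane ring second; both ketal epimers converge on one cation in step 9.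

**Step 6**
Reactants: 12 3-(chloromethyl)furan; 13 2-methyl-2-vinyloxirane (racemic)
Product: 15 (2E)-5-(furan-3-yl)-2-methylpent-2-en-1-ol, via Grignard reagent 14 (not isolated)
Conditions: Mg, THF, 0 °C; then CuI (10 mol%), 13, −30 °C; aq NH4Cl; minor Z isomer removed on AgNO3-impregnated silica
Reagents that add atoms: none
Why: Copper-catalysed SN2' opening of the vinyl oxirane by the Grignard reagent should give the 2-methylallylic alcohol mainly as the E isomer.

**Step 7**
Reactants: 15 (2E)-5-(furan-3-yl)-2-methylpent-2-en-1-ol
Product: 16 3-[(3E)-5-bromo-4-methylpent-3-en-1-yl]furan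
Conditions: CBr4, PPh3, CH2Cl2, −20 to 0 °C; used crude
Reagents that add atoms: tetrabromomethane BrC(Br)(Br)Br
Why: Appel bromination: bromide displaces the alkoxyphosphonium group by SN2 at the primary allylic carbon without transposition, under neutral conditions that spare the furan.

**Step 8**
Reactants: 16 3-[(3E)-5-bromo-4-methylpent-3-en-1-yl]furan; 17 ethyl vinyl ether (ethoxyethene)
Product: 19 3-[(3E)-6-ethoxy-4-methylhepta-3,6-dien-1-yl]furan, via 1-ethoxyvinyllithium 18 (not isolated)
Conditions: 17 (3 equiv), t-BuLi, THF, −78 to 0 °C; then 16, −78 °C to rt; aq NaHCO3; Et3N-deactivated silica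
Reagents that add atoms: none
Why: α-Lithiation of the vinyl ether gives an acyl anion equivalent whose SN2 alkylation installs the future ketone as its terminal enol ether, a regiochemistry that enolization of the β,γ-unsaturated methyl ketone could not give.

**Step 9**
Reactants: 11 (5S)-5-[(2R)-5-methoxy-5-methyloxolan-2-yl]-5-methyloxolan-2-one; 19 3-[(3E)-6-ethoxy-4-methylhepta-3,6-dien-1-yl]furan
Product: 21 (5S)-5-[(2R,5R)-5-[(4E)-7-(furan-3-yl)-4-methyl-2-oxohept-4-en-1-yl]-5-methyloxolan-2-yl]-5-methyloxolan-2-one (CNP0156092.1), via mixed ketal 20 (not isolated)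
Conditions: Me3SiOTf (0.2 equiv), 2,6-di-tert-butyl-4-methylpyridine (0.1 equiv), CH2Cl2, −78 °C, slow addition of 19 (1.3 equiv); then 0.5 M aq HCl/THF, 0 °C
Reagents that add atoms: water O
Why: Me3SiOTf ionizes ketal 11 to the 2-methyloxolan-2-ylium ion, the terminal CH2 of enol ether 19 attacks it to form the bond between the quaternary oxolane carbon and the ketone α-methylene, and the resulting ethoxycarbenium ion is captured by MeOSiMe3 as mixed ketal 20, which dilute acid hydrolyses to the ketone without moving the β,γ-olefin. The closest known reaction type is the Lewis-acid-mediated addition of enol ethers and silyl enol ethers to acetals and ketals (Mukaiyama-type aldol of acetals, Müller-Cunradi–Pieroh condensation, C-glycosidation of cyclic oxocarbenium ions). No ring is closed in this step; both rings are in place and the step makes the last skeletal bond. The new quaternary stereocentre is controlled by the oxolane CH across the ring oxygen: its substituent is the fully substituted lactone carbon, so the nucleophile should enter the planar cation on the face anti to it (inside attack on the envelope that keeps this group away from the incoming chain), which places the ketone chain trans and the methyl cis to the lactone, the (2R,5R) oxolane. The step needs this facial selectivity, which rests only on the bulk of the lactone-bearing substituent and is the main uncertainty. It also needs chemoselectivity for the enol ether over the furan and the trisubstituted olefin, which the much higher π-nucleophilicity of a 2-alkoxyalkene should secure, while slow addition and the hindered pyridine limit reaction of the ethoxycarbenium ion with a second enol ether.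

**Compound list**
1 | 2-(2-bromoethyl)-2-methyl-1,3-dioxolane | CC1(CCBr)OCCO1 | starting material
2 | methacrolein (2-methylprop-2-enal) | C=C(C)C=O | starting material
3 | [2-(2-methyl-1,3-dioxolan-2-yl)ethyl]magnesium bromide | CC1(CC[Mg]Br)OCCO1 | intermediate
4 | 2-methyl-5-(2-methyl-1,3-dioxolan-2-yl)pent-1-en-3-ol (racemic) | C=C(C)C(O)CCC1(C)OCCO1 | intermediate
5 | triethyl orthoacetate | CC(OCC)(OCC)OCC | starting material
6 | 2-{3-[(1-ethoxyethenyl)oxy]-4-methylpent-4-en-1-yl}-2-methyl-1,3-dioxolane | C=C(OCC)OC(CCC1(C)OCCO1)C(C)=C | intermediate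
7 | ethyl (4E)-4-methyl-7-(2-methyl-1,3-dioxolan-2-yl)hept-4-enoate | CCOC(=O)CC/C(C)=C/CCC1(C)OCCO1 | intermediate
8 | ethyl 3-[(2R,3R)-2-methyl-3-[2-(2-methyl-1,3-dioxolan-2-yl)ethyl]oxiran-2-yl]propanoate | CCOC(=O)CC[C@@]1(C)O[C@@H]1CCC1(C)OCCO1 | intermediate
9 | 3-[(2R,3R)-2-methyl-3-[2-(2-methyl-1,3-dioxolan-2-yl)ethyl]oxiran-2-yl]propanoic acid | OC(=O)CC[C@@]1(C)O[C@@H]1CCC1(C)OCCO1 | intermediate
10 | (5S)-5-[(1R)-1-hydroxy-3-(2-methyl-1,3-dioxolan-2-yl)propyl]-5-methyloxolan-2-one | CC1(CC[C@@H](O)[C@]2(C)CCC(=O)O2)OCCO1 | intermediate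
11 | (5S)-5-[(2R)-5-methoxy-5-methyloxolan-2-yl]-5-methyloxolan-2-one (epimers at the ketal carbon) | COC1(C)CC[C@H]([C@]2(C)CCC(=O)O2)O1 | intermediate
12 | 3-(chloromethyl)furan | ClCc1ccoc1 | starting material
13 | 2-methyl-2-vinyloxirane (racemic) | C=CC1(C)CO1 | starting material
14 | (furan-3-ylmethyl)magnesium chloride | Cl[Mg]Cc1ccoc1 | intermediate
15 | (2E)-5-(furan-3-yl)-2-methylpent-2-en-1-ol | OC/C(C)=C/CCc1ccoc1 | intermediate
16 | 3-[(3E)-5-bromo-4-methylpent-3-en-1-yl]furan | BrC/C(C)=C/CCc1ccoc1 | intermediate
17 | ethyl vinyl ether (ethoxyethene) | C=COCC | starting material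
18 | 1-ethoxyvinyllithium | [Li]C(=C)OCC | intermediate
19 | 3-[(3E)-6-ethoxy-4-methylhepta-3,6-dien-1-yl]furan | C=C(OCC)C/C(C)=C/CCc1ccoc1 | intermediate
20 | (5S)-5-[(2R,5R)-5-[(4E)-2-ethoxy-7-(furan-3-yl)-2-methoxy-4-methylhept-4-en-1-yl]-5-methyloxolan-2-yl]-5-methyloxolan-2-one (epimers at the ketal carbon) | CCOC(OC)(C[C@@]1(C)CC[C@H]([C@]2(C)CCC(=O)O2)O1)C/C(C)=C/CCc1ccoc1 | intermediate
21 | (5S)-5-[(2R,5R)-5-[(4E)-7-(furan-3-yl)-4-methyl-2-oxohept-4-en-1-yl]-5-methyloxolan-2-yl]-5-methyloxolan-2-one | C/C(=C\CCc1ccoc1)CC(=O)C[C@@]1(C)CC[C@H]([C@]2(C)CCC(=O)O2)O1 | target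

**Count**
Total steps: 9. Longest linear sequence: 6 (steps 1–5 and 9); the side chain takes steps 6–8.

**Steps most likely to fail**

Step 9. The oxolanylium ion may be captured on both faces, because the 1,4-induction across the ring oxygen is weak, and the ethoxycarbenium intermediate may be consumed by a second enol ether. The fallback sets out from 11 and 16 and comes back at 21; it makes the same bond with a two-carbon silyl nucleophile and completes the ketone by sulfone acylation. Ketal 11 would react with 1-(phenylsulfanyl)-1-(trimethylsilyloxy)ethene F1 (from S-phenyl thioacetate, LiN(i-Pr)2, Me3SiCl) under Me3SiOTf catalysis to give S-phenyl 2-[(2R,5R)-2-methyl-5-[(2S)-2-methyl-5-oxooxolan-2-yl]oxolan-2-yl]ethanethioate F2. This is a neutral product in which no cation survives, and its epimers at the quaternary carbon can be separated before the side chain is spent. Bromide 16 with PhSO2Na (DMF) would give 3-[(3E)-5-(benzenesulfonyl)-4-methylpent-3-en-1-yl]furan F3. Its lithio derivative (n-BuLi, THF, −78 °C, 2 equiv) would be acylated by F2 in preference to the lactone to give the β-keto sulfone F4. SmI2 (THF/MeOH, −78 °C) would remove the sulfonyl group with kinetic α-protonation and return 21.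

Step 8. The basic organolithium may attack the allylic bromide by SN2', elimination or halogen–metal exchange, and the enol ether may hydrolyse on isolation. The fallback sets out from 16 and comes back at 19: Stille coupling of 16 with purchased tributyl(1-ethoxyvinyl)stannane (Pd(PPh3)4, THF, 50 °C). This neutral cross-coupling through the allylpalladium complex should join at the primary terminus and keep the E olefin; it makes no new compound.

Step 6. Wurtz-type homocoupling may occur while the furylmethyl Grignard reagent forms, and Z olefin may leak through the SN2' opening. The fallback sets out from 12 and comes back at 15; the olefin geometry is set by a stabilised Wittig reaction instead. Chloride 12 with LiCH2CN (THF, −78 °C) would give 3-(furan-3-yl)propanenitrile F5. i-Bu2AlH (−78 °C) would give 3-(furan-3-yl)propanal F6. Ph3P=C(CH3)CO2Et (CH2Cl2, rt) would give ethyl (2E)-5-(furan-3-yl)-2-methylpent-2-enoate F7, and i-Bu2AlH would reduce it to 15.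

**Further compounds**
F1 | step 9 | 1-(phenylsulfanyl)-1-(trimethylsilyloxy)ethene | C=C(O[Si](C)(C)C)Sc1ccccc1
F2 | step 9 | S-phenyl 2-[(2R,5R)-2-methyl-5-[(2S)-2-methyl-5-oxooxolan-2-yl]oxolan-2-yl]ethanethioate | O=C(C[C@@]1(C)CC[C@H]([C@]2(C)CCC(=O)O2)O1)Sc1ccccc1
F3 | step 9 | 3-[(3E)-5-(benzenesulfonyl)-4-methylpent-3-en-1-yl]furan | O=S(=O)(C/C(C)=C/CCc1ccoc1)c1ccccc1
F4 | step 9 | (5S)-5-[(2R,5R)-5-[(4E)-3-(benzenesulfonyl)-7-(furan-3-yl)-4-methyl-2-oxohept-4-en-1-yl]-5-methyloxolan-2-yl]-5-methyloxolan-2-one (epimers at the sulfonyl carbon) | O=C(C[C@@]1(C)CC[C@H]([C@]2(C)CCC(=O)O2)O1)C(/C(C)=C/CCc1ccoc1)S(=O)(=O)c1ccccc1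
F0 | step 8 | none | none
F5 | step 6 | 3-(furan-3-yl)propanenitrile | N#CCCc1ccoc1
F6 | step 6 | 3-(furan-3-yl)propanal | O=CCCc1ccoc1
F7 | step 6 | ethyl (2E)-5-(furan-3-yl)-2-methylpent-2-enoate | CCOC(=O)/C(C)=C/CCc1ccoc1
A1 | direct plan | (3R,6E)-7-(1-hydroxycyclopropyl)-3-methyloct-6-ene-1,3-diol | OCC[C@](C)(O)CC/C=C(\C)C1(O)CC1
A2 | direct plan | 2-[(2R,5R)-2-methyl-5-[(2S)-2-methyl-5-oxooxolan-2-yl]oxolan-2-yl]acetaldehyde | O=CC[C@@]1(C)CC[C@H]([C@]2(C)CCC(=O)O2)O1
A3 | direct plan | 3-[(3E)-5-chloro-4-methylpent-3-en-1-yl]furan | ClC/C(C)=C/CCc1ccoc1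
A4 | direct plan | (5S)-5-[(2R,5R)-5-[(4E)-7-(furan-3-yl)-2-hydroxy-4-methylhept-4-en-1-yl]-5-methyloxolan-2-yl]-5-methyloxolan-2-one (both carbinol epimers) | C/C(=C\CCc1ccoc1)CC(O)C[C@@]1(C)CC[C@H]([C@]2(C)CCC(=O)O2)O1
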